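The neighbouring flask with less incoming ligand comes last; first comes the flask itself, run in four vessels.

in all of them: incoming ligand 0.600 equiv
- spring: starting complex 0.50 M; time 15 min; a tube with plug flow, the mixed feed as stated, residence time 15 min
- summer: starting complex 0.50 M; one stirred flow tank at steady state, fed with the mixture as stated, mean residence time 15 min
- winter: starting complex 0.50 M (fed, over 12.0 min); time 15 min; all but starting complex at the start; starting complex goes in evenly over 12.0 min, the run ends at 15 min
- dawn: starting complex 0.50 M; time 15 min; everything together in a closed stirred flask, run for 15 min

    starting complex + incoming ligand ⇌ leaving ligand + complex with one exchanged (K1 = 2.4, k1 = 0.023 M⁻¹ s⁻¹)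
    complex with one exchanged ⇌ isomer of the product (K2 = 0.36, k2 = 0.12 s⁻¹)
    complex with one exchanged + incoming ligand ⇌ leaving ligand + complex with two exchanged (K3 = 0.59, k3 = 0.0027 M⁻¹ s⁻¹)

- the set-up with the highest amount of complex with one exchanged at the outlet or at the end, in percent of the starting complex put in ("none" if the first two lie within 2 percentage points) (spring / summer / winter / dawn / none)
- amount of complex with one exchanged at the outlet or at the end, in percent of the starting complex put in, spring
- amount of complex with one exchanged at the outlet or at the end, in percent of the starting complex put in, summer
- amount of complex with one exchanged at the outlet or at the end, in percent of the starting complex put in, winter
- amount of complex with one exchanged at the outlet or at the end, in percent of the starting complex put in, dawn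

- the stated concentrations are those of everything mixed, before any reaction; amounts are the same in each set-up
- the feed brings no volume worth counting
- run time (spring): 15 min

Incoming ligand, at 0.600 equiv, is the limiting reagent by charge, and counting turnovers shows which steps finish within the run. At the charged ligand, the first exchange gets 8.96 forward half-lives in 15 min. The isomerisation relaxes with a half-life of 1.53 s, far shorter than the run. So the reckoning by hand puts both at equilibrium, with complex with one exchanged and the isomer as one pool, whose constant is the first constant times one plus the second, 3.26.

Call x the share of starting complex exchanged. Then x squared equals that constant times what remains of starting complex times what remains of ligand, which gives 47.1 %. The two-step ceiling, the part of that pool standing as complex with one exchanged before any second exchange, is 34.7 %, the bound from above.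

For the bound from below, the second exchange is counted at the ligand free under the ceiling, 0.0644 M, which gives 0.156 turnovers in the run. Taken forward only and charged wholly to complex with one exchanged, they leave 29.6 % in tube and flask. Ligand starts higher than the figure used, so this floor is an estimate and not a strict bound.

Plug flow gives each slice of feed the flask's clock, so tube and flask share one history. The tank and the dosed run get no figure by hand here. Both are expected lower, which leaves tube and flask as the top two, tied, and the call at none.

The forecast gives 31.2 % for spring, 28.4 % for summer, 30.2 % for winter and 31.2 % for dawn, calls none, and holds that “the yield is set mainly by that equilibrium”; its spring value stands inside the bracket, lower than the ceiling and higher than the floor.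

The simulation gives 31.1 % for spring, 28.4 % for summer, 30.5 % for winter and 31.1 % for dawn, and the call is none. Spring lies 3.6 percentage points under the ceiling and higher than the floor.

The neighbouring flask is spring with 0.240 equiv of incoming ligand. The same balance gives an exchanged share of 22.1 %, so its ceiling is 16.2 %. Free ligand under that ceiling is 0.00959 M, which allows the second exchange 0.0233 turnovers, fewer than in spring. That flask ends with 0.409 % of complex with two exchanged and 15.7 % of complex with one exchanged, 0.50 points under its ceiling.

All constants were set for the occasion; the flask was simulated.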